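**Retrosynthetic overview**

1. Target ⇐ fluoride desilylation ⇐ B-alkyl Suzuki–Miyaura coupling (9-BBN hydroboration of an exocyclic methylene, then silyl-protected 4-bromoguaiacol, ring E) ⇐ 2,3-cis-2-aryl-3-(silyloxymethyl)-4-methylideneoxolane.
2. Oxolane (last ring closed) ⇐ one-flask formal [3+2] annulation: chiral-phosphoric-acid-catalysed syn-allylboration of the bis(dihydrobenzofuran) aldehyde with a 2-(chloromethyl)allyl pinacolboronate, then 5-exo-tet etherification.
3. Enabling feature: in the oxolane O1–C7–C8–C8'–C9', C7 is a benzylic carbon bearing the ring oxygen (an aldehyde carbon), C8' carries only a CH2Ar branch (so it can be sp2 with an exocyclic CH2, the former B–CH2), and C9' is primary (it can carry the leaving group); the C7/C8 cis relation maps onto a syn Zimmerman–Traxler adduct.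
4. Aldehyde ⇐ two rounds of Evans syn-aldol / LiBH4 / acid-mediated trans-selective benzylic cyclisation / silylation / Br-to-CHO exchange, using the (S)- and then the (R)-oxazolidinone imide, both made from one arylacetyl fluoride.
5. Ring order: benzene rings are bought (vanillin, 4-bromoguaiacol); dihydrobenzofuran B (next to the terminal guaiacyl ring D) first, then dihydrobenzofuran A, then the oxolane.

Key step: step 25

Remark on the structure: read from the SMILES, the oxolane is the all-cis (2R,3R,4R) isomer (aryl, CH2OH and arylmethyl on one face), and the two trans-dihydrobenzofurans are (2R,3S) (unit A, on the oxolane) and (2S,3R) (unit B); the route is planned for exactly this isomer.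
Assumption: the (R)-configured phosphoric acid TRIP delivers the allyl group to the Re face of this aryl aldehyde, as it does with simple benzaldehydes; Re-face attack gives the required (R) configuration at C7.
Abbreviations: TIPS = triisopropylsilyl, TBS = tert-butyldimethylsilyl, MOM = methoxymethyl, Bpin = 4,4,5,5-tetramethyl-1,3,2-dioxaborolan-2-yl, TRIP = 3,3'-bis(2,4,6-triisopropylphenyl)-1,1'-binaphthyl-2,2'-diyl hydrogen phosphate.

**Route**

Step 1
Reactants: 1 4-bromo-2-methoxyphenol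
Product: 2 4-bromo-2-iodo-6-methoxyphenol
Conditions: NIS, TsOH·H2O (10 mol%), MeCN, 0 °C to rt
Reagents that add atoms: N-iodosuccinimide, O=C1CCC(=O)N1I
Why: Electrophilic aromatic iodination; the para position is blocked by bromine, so the only free position ortho to the phenol is iodinated.

Step 2
Reactants: 2 4-bromo-2-iodo-6-methoxyphenol
Product: 3 5-bromo-1-iodo-3-methoxy-2-(methoxymethoxy)benzene
Conditions: MOMCl, iPr2NEt, CH2Cl2, 0 °C to rt
Reagents that add atoms: chloromethyl methyl ether, COCCl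
Why: Standard O-alkylation of the phenol; MOM is chosen because it is lost later in the same acidic step that closes the dihydrobenzofuran.

Step 3
Reactants: 3 5-bromo-1-iodo-3-methoxy-2-(methoxymethoxy)benzene; 4 diethyl malonate
Product: 5 diethyl 2-[5-bromo-3-methoxy-2-(methoxymethoxy)phenyl]malonate
Conditions: CuI (10 mol%), 2-picolinic acid (20 mol%), Cs2CO3, 1,4-dioxane, 40 °C
Reagents that add atoms: none
Why: Copper-catalysed C-arylation of a malonate (Hurtley/Ullmann type), which should be chemoselective for the C–I bond over the C–Br bond.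

Step 4
Reactants: 5 diethyl 2-[5-bromo-3-methoxy-2-(methoxymethoxy)phenyl]malonate
Product: 6 2-[5-bromo-3-methoxy-2-(methoxymethoxy)phenyl]acetic acid
Conditions: NaOH, EtOH/H2O, 60 °C; 1 M HCl to pH 3, 0 °C; toluene, 90 °C
Reagents that add atoms: sodium hydroxide, [Na+].[OH-]
Why: Saponification and thermal decarboxylation of the arylmalonic acid (malonic ester synthesis); the aryl MOM ether should survive brief exposure to pH 3.

Step 5
Reactants: 6 2-[5-bromo-3-methoxy-2-(methoxymethoxy)phenyl]acetic acid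
Product: 7 2-[5-bromo-3-methoxy-2-(methoxymethoxy)phenyl]acetyl fluoride
Conditions: cyanuric fluoride, pyridine, CH2Cl2, −10 °C to rt; cold aqueous wash
Reagents that add atoms: cyanuric fluoride (2,4,6-trifluoro-1,3,5-triazine), Fc1nc(F)nc(F)n1
Why: Conversion of the carboxylic acid into its acyl fluoride with cyanuric fluoride (Olah acyl fluoride synthesis); the acyl fluoride is stable enough to be isolated after a cold aqueous wash and serves as the one acyl donor for both auxiliaries, and the pyridine-buffered medium should spare the MOM acetal.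

Step 6
Reactants: 7 2-[5-bromo-3-methoxy-2-(methoxymethoxy)phenyl]acetyl fluoride; 8 (S)-4-benzyl-1,3-oxazolidin-2-one
Product: 9 (S)-4-benzyl-3-{[5-bromo-3-methoxy-2-(methoxymethoxy)phenyl]acetyl}-1,3-oxazolidin-2-one
Conditions: iPr2NEt, CH2Cl2, 0 °C to rt
Reagents that add atoms: none
Why: N-acylation of the oxazolidinone by the acid fluoride under mild amine-base conditions (acyl transfer with fluoride as the leaving group); no stereocentre is formed and that of the auxiliary is not touched.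

Step 7
Reactants: 7 2-[5-bromo-3-methoxy-2-(methoxymethoxy)phenyl]acetyl fluoride; 10 (R)-4-benzyl-1,3-oxazolidin-2-one
Product: 11 (R)-4-benzyl-3-{[5-bromo-3-methoxy-2-(methoxymethoxy)phenyl]acetyl}-1,3-oxazolidin-2-one
Conditions: iPr2NEt, CH2Cl2, 0 °C to rt
Reagents that add atoms: none
Why: Same N-acylation by the acid fluoride with the enantiomeric auxiliary, which will later give dihydrobenzofuran A in the opposite absolute sense.

Step 8
Reactants: 12 vanillin (4-hydroxy-3-methoxybenzaldehyde)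
Product: 13 3-methoxy-4-(triisopropylsilyloxy)benzaldehyde
Conditions: TIPSCl, imidazole, DMF, rt
Reagents that add atoms: chlorotriisopropylsilane, CC(C)[Si](Cl)(C(C)C)C(C)C
Why: Silylation of the phenol; the aryl TIPS ether should survive the later acid, borohydride and organolithium steps and is removed by fluoride at the end.

Step 9
Reactants: 9 (S)-configured arylacetyl imide; 13 3-methoxy-4-(triisopropylsilyloxy)benzaldehyde
Product: 15 (4S)-4-benzyl-3-[(2S,3S)-2-[5-bromo-3-methoxy-2-(methoxymethoxy)phenyl]-3-hydroxy-3-[3-methoxy-4-(triisopropylsilyloxy)phenyl]propanoyl]-1,3-oxazolidin-2-one, via Z-boron enolate 14 (not isolated)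
Conditions: Bu2BOTf, iPr2NEt, CH2Cl2, −78 to 0 °C; then 13, −78 to 0 °C; pH 7 buffer/MeOH
Reagents that add atoms: none
Why: Evans syn-aldol reaction: the Z-boron enolate reacts through a Zimmerman–Traxler chair on the enolate face left open by the (S)-benzyl auxiliary, which should give the (2S,3S) syn adduct and so fix C3 of dihydrobenzofuran B.

Step 10
Reactants: 15 syn-aldol imide
Product: 16 (1S,2R)-2-[5-bromo-3-methoxy-2-(methoxymethoxy)phenyl]-1-[3-methoxy-4-(triisopropylsilyloxy)phenyl]propane-1,3-diol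
Conditions: LiBH4, THF/MeOH, 0 °C
Reagents that add atoms: none
Why: Reductive cleavage of the N-acyl oxazolidinone to the primary alcohol; the aryl bromide, MOM and TIPS groups and both stereocentres should be untouched (the descriptor at C2 changes only by the priority rules).

Step 11
Reactants: 16 MOM-protected 1,3-diol
Product: 18 [(2S,3R)-5-bromo-7-methoxy-2-[3-methoxy-4-(triisopropylsilyloxy)phenyl]-2,3-dihydro-1-benzofuran-3-yl]methanol, via phenol triol 17 (not isolated)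
Conditions: HCl (1.25 M in MeOH), 40 °C
Reagents that add atoms: none
Why: Acidic methanolysis of the MOM acetal, then SN1 ionisation of the electron-rich benzylic alcohol and 5-membered ring closure by the phenol; C3 comes from the aldol, and C2 should settle trans to the hydroxymethyl group because the benzylic C–O bond forms reversibly (thermodynamic control).

Step 12
Reactants: 18 dihydrobenzofuran B alcohol
Product: 19 {[(2S,3R)-5-bromo-7-methoxy-2-[3-methoxy-4-(triisopropylsilyloxy)phenyl]-2,3-dihydro-1-benzofuran-3-yl]methoxy}(tert-butyl)dimethylsilane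
Conditions: TBSCl, imidazole, DMF, rt
Reagents that add atoms: tert-butylchlorodimethylsilane, CC(C)(C)[Si](C)(C)Cl
Why: Standard silylation of the primary alcohol so that the bromine–lithium exchange and the next boron aldol can be run.

Step 13
Reactants: 19 silylated aryl bromide
Product: 21 (2S,3R)-3-[(tert-butyldimethylsilyloxy)methyl]-7-methoxy-2-[3-methoxy-4-(triisopropylsilyloxy)phenyl]-2,3-dihydro-1-benzofuran-5-carbaldehyde, via aryllithium 20 (not isolated)
Conditions: n-BuLi, THF, −78 °C; DMF, −78 to 0 °C; AcOH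
Reagents that add atoms: N,N-dimethylformamide, CN(C)C=O
Why: Bromine–lithium exchange and formylation with DMF (Bouveault aldehyde synthesis); exchange should be much faster than deprotonation of the benzylic C2–H at −78 °C.

Step 14
Reactants: 11 (R)-configured arylacetyl imide; 21 dihydrobenzofuran B aldehyde
Product: 23 (4R)-4-benzyl-3-[(2R,3R)-2-[5-bromo-3-methoxy-2-(methoxymethoxy)phenyl]-3-[(2S,3R)-3-[(tert-butyldimethylsilyloxy)methyl]-7-methoxy-2-[3-methoxy-4-(triisopropylsilyloxy)phenyl]-2,3-dihydro-1-benzofuran-5-yl]-3-hydroxypropanoyl]-1,3-oxazolidin-2-one, via Z-boron enolate 22 (not isolated)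
Conditions: Bu2BOTf, iPr2NEt, CH2Cl2, −78 to 0 °C; then 21, −78 to 0 °C; pH 7 buffer/MeOH
Reagents that add atoms: none
Why: Second Evans syn-aldol reaction, now with the (R)-auxiliary, which should give the (2R,3R) adduct and so fix C3 of dihydrobenzofuran A in the sense opposite to unit B; the stereocentres of 21 are remote and should not interfere.

Step 15
Reactants: 23 syn-aldol imide
Product: 24 (1R,2S)-2-[5-bromo-3-methoxy-2-(methoxymethoxy)phenyl]-1-[(2S,3R)-3-[(tert-butyldimethylsilyloxy)methyl]-7-methoxy-2-[3-methoxy-4-(triisopropylsilyloxy)phenyl]-2,3-dihydro-1-benzofuran-5-yl]propane-1,3-diol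
Conditions: LiBH4, THF/MeOH, 0 °C
Reagents that add atoms: none
Why: Reductive removal of the auxiliary as in step 10; silyl ethers and the aryl bromide should be inert to LiBH4.

Step 16
Reactants: 24 MOM-protected 1,3-diol
Product: 26 [(2R,3S)-5-bromo-2-[(2S,3R)-3-(hydroxymethyl)-7-methoxy-2-[3-methoxy-4-(triisopropylsilyloxy)phenyl]-2,3-dihydro-1-benzofuran-5-yl]-7-methoxy-2,3-dihydro-1-benzofuran-3-yl]methanol, via phenolic tetraol 25 (not isolated)
Conditions: HCl (1.25 M in MeOH), 40 °C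
Reagents that add atoms: none
Why: Acidic loss of the MOM group and of the primary TBS ether, then SN1 benzylic cyclisation (the cation is para to the ring oxygen of unit B); C2 of unit A should again settle trans to its hydroxymethyl group, and unit B is already the thermodynamic trans isomer, so reversible opening cannot change it.

Step 17
Reactants: 26 bis(dihydrobenzofuran) bromo diol
Product: 27 (2R,3S)-5-bromo-3-[(tert-butyldimethylsilyloxy)methyl]-2-[(2S,3R)-3-[(tert-butyldimethylsilyloxy)methyl]-7-methoxy-2-[3-methoxy-4-(triisopropylsilyloxy)phenyl]-2,3-dihydro-1-benzofuran-5-yl]-7-methoxy-2,3-dihydro-1-benzofuran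
Conditions: TBSCl (2.5 equiv), imidazole, DMF, rt
Reagents that add atoms: tert-butylchlorodimethylsilane, CC(C)(C)[Si](C)(C)Cl
Why: Standard silylation of both primary alcohols in one operation.

Step 18
Reactants: 27 bis-silylated aryl bromide
Product: 29 (2R,3S)-3-[(tert-butyldimethylsilyloxy)methyl]-2-[(2S,3R)-3-[(tert-butyldimethylsilyloxy)methyl]-7-methoxy-2-[3-methoxy-4-(triisopropylsilyloxy)phenyl]-2,3-dihydro-1-benzofuran-5-yl]-7-methoxy-2,3-dihydro-1-benzofuran-5-carbaldehyde, via aryllithium 28 (not isolated)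
Conditions: n-BuLi, THF, −78 °C; DMF, −78 to 0 °C; AcOH
Reagents that add atoms: N,N-dimethylformamide, CN(C)C=O
Why: Bromine–lithium exchange and formylation as in step 13; the new aldehyde carbon becomes C7 of the oxolane.

Step 19
Reactants: 30 but-2-yne-1,4-diol
Product: 31 4-(triisopropylsilyloxy)but-2-yn-1-ol
Conditions: TIPSCl (0.33 equiv relative to the diol), imidazole, DMF, 0 °C
Reagents that add atoms: chlorotriisopropylsilane, CC(C)[Si](Cl)(C(C)C)C(C)C
Why: Statistical mono-silylation of a symmetrical diol used in excess.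

Step 20
Reactants: 31 4-(triisopropylsilyloxy)but-2-yn-1-ol
Product: 32 (Z)-2-(tributylstannyl)-4-(triisopropylsilyloxy)but-2-en-1-ol
Conditions: Bu3SnH, [Cp*RuCl]4 (1.25 mol%), CH2Cl2, rt
Reagents that add atoms: tributyltin hydride, CCCC[SnH](CCCC)CCCC
Why: Ruthenium-catalysed trans-hydrostannation of a propargylic alcohol: the free hydroxyl should direct tin to the proximal alkyne carbon, and anti addition of H and Sn places tin cis to the CH2OTIPS group.

Step 21
Reactants: 32 alkenylstannane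
Product: 33 (Z)-2-iodo-4-(triisopropylsilyloxy)but-2-en-1-ol
Conditions: I2, CH2Cl2, 0 °C
Reagents that add atoms: iodine, II
Why: Iododestannylation with retention of alkene geometry.

Step 22
Reactants: 33 alkenyl iodide; 34 2-(iodomethyl)-4,4,5,5-tetramethyl-1,3,2-dioxaborolane
Product: 36 (E)-2-[(4,4,5,5-tetramethyl-1,3,2-dioxaborolan-2-yl)methyl]-4-(triisopropylsilyloxy)but-2-en-1-ol, via borylmethylzinc iodide 35 (not isolated)
Conditions: Zn dust, THF, rt (34 to 35); then 33, Pd(OAc)2 (2 mol%), SPhos (4 mol%), THF, rt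
Reagents that add atoms: none
Why: Negishi coupling of the alkenyl iodide with the borylmethylzinc reagent, stereoretentive at the alkene, so CH2Bpin ends cis to CH2OTIPS; this coupling type tolerates a free hydroxyl.

Step 23
Reactants: 36 allylboronate alcohol
Product: 38 2-[(E)-2-(chloromethyl)-4-(triisopropylsilyloxy)but-2-en-1-yl]-4,4,5,5-tetramethyl-1,3,2-dioxaborolane, via allylic mesylate 37 (not isolated)
Conditions: MsCl, 2,4,6-collidine, LiCl, DMF, 0 °C
Reagents that add atoms: lithium chloride, [Li+].[Cl-]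
Why: Mesylation and in situ SN2 chloride displacement of a primary allylic alcohol under near-neutral conditions, which the pinacol allylboronate should tolerate; the alkene geometry is not touched.

Step 24
Reactants: 1 4-bromo-2-methoxyphenol
Product: 39 (4-bromo-2-methoxyphenoxy)triisopropylsilane
Conditions: TIPSCl, imidazole, DMF, rt
Reagents that add atoms: chlorotriisopropylsilane, CC(C)[Si](Cl)(C(C)C)C(C)C
Why: Silylation of the phenol of the ring E coupling partner.

Step 25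
Reactants: 29 bis(dihydrobenzofuran) aldehyde; 38 2-(chloromethyl)allyl pinacolboronate
Product: 41 (2R,3R)-2-[(2R,3S)-3-[(tert-butyldimethylsilyloxy)methyl]-2-[(2S,3R)-3-[(tert-butyldimethylsilyloxy)methyl]-7-methoxy-2-[3-methoxy-4-(triisopropylsilyloxy)phenyl]-2,3-dihydro-1-benzofuran-5-yl]-7-methoxy-2,3-dihydro-1-benzofuran-5-yl]-4-methylidene-3-[(triisopropylsilyloxy)methyl]oxolane, via syn chloro borate 40 (not isolated)
Conditions: 38 (1.5 equiv), (R)-TRIP (10 mol%), 4 Å MS, toluene, −30 °C; then KOtBu, THF, −40 to 0 °C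
Reagents that add atoms: none
Why: The phosphoric acid activates the pinacol boronate by hydrogen bonding, and the allyl group is transferred through a closed six-membered chair transition state; the closest known reaction type is the chiral-phosphoric-acid-catalysed allyl- and crotylboration of aryl aldehydes with pinacol allylboronates, here followed by an intramolecular Williamson etherification as with bifunctional 2-(halomethyl)allyl metal reagents. C7 is set by the catalyst, which should direct addition to the Re face of the aldehyde, the stereocentres of 29 being too remote to interfere. C8 is set by the chair: in 38 the CH2OTIPS group is cis to CH2Bpin and therefore axial, which gives the syn adduct 40 and, after ring closure, the 2,3-cis oxolane. The ring closes by 5-exo-tet O-alkylation of the C7 alkoxide (released from the borate by KOtBu) on the primary allylic chloride; SN2 and SN2' attack give the same product. The C7–O bond is never broken and the medium is basic, so the acid-labile benzylic centre keeps its configuration. The selectivities needed are catalyst control of the aldehyde face, syn over anti (secured by the geometric purity of 38 from the trans-hydrostannation) and ring closure faster than 1,3 O-to-O silyl migration (secured by the bulky TIPS group and low temperature).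

Step 26
Reactants: 41 4-methylideneoxolane; 39 (4-bromo-2-methoxyphenoxy)triisopropylsilane
Product: 43 (2R,3R,4R)-2-[(2R,3S)-3-[(tert-butyldimethylsilyloxy)methyl]-2-[(2S,3R)-3-[(tert-butyldimethylsilyloxy)methyl]-7-methoxy-2-[3-methoxy-4-(triisopropylsilyloxy)phenyl]-2,3-dihydro-1-benzofuran-5-yl]-7-methoxy-2,3-dihydro-1-benzofuran-5-yl]-4-[3-methoxy-4-(triisopropylsilyloxy)benzyl]-3-[(triisopropylsilyloxy)methyl]oxolane, via alkyl-9-BBN 42 (not isolated)
Conditions: 9-BBN-H, THF, rt; then 39, PdCl2(dppf) (5 mol%), K3PO4 (3 M aq), DMF, 50 °C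
Reagents that add atoms: none
Why: Hydroboration of the exocyclic alkene from the face anti to the cis C2-aryl and C3-CH2OTIPS groups puts H on C4 trans to them and the CH2–B arm cis (all-cis, sets C8'), and the B-alkyl Suzuki–Miyaura coupling then turns the former B–CH2 carbon of 38 into the benzylic CH2 of ring E.

Step 27
Reactants: 43 penta-silyl ether
Product: 44 target, (2R,3R,4R)-2-[(2R,3S)-3-(hydroxymethyl)-2-[(2S,3R)-3-(hydroxymethyl)-2-(4-hydroxy-3-methoxyphenyl)-7-methoxy-2,3-dihydro-1-benzofuran-5-yl]-7-methoxy-2,3-dihydro-1-benzofuran-5-yl]-3-(hydroxymethyl)-4-(4-hydroxy-3-methoxybenzyl)oxolane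
Conditions: TBAF (8 equiv), AcOH (8 equiv), THF, 0 °C to rt
Reagents that add atoms: none
Why: Global fluoride desilylation of two aryl TIPS, one alkyl TIPS and two alkyl TBS ethers; buffering with AcOH and the absence of strong acid should leave the all-cis benzylic oxolane centre and the trans-dihydrobenzofurans unchanged.

**Compound list**

1 | 4-bromo-2-methoxyphenol | COc1cc(Br)ccc1O | starting material
2 | 4-bromo-2-iodo-6-methoxyphenol | COc1cc(Br)cc(I)c1O | intermediate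
3 | 5-bromo-1-iodo-3-methoxy-2-(methoxymethoxy)benzene | COCOc1c(I)cc(Br)cc1OC | intermediate
4 | diethyl malonate | CCOC(=O)CC(=O)OCC | starting material
5 | diethyl 2-[5-bromo-3-methoxy-2-(methoxymethoxy)phenyl]malonate | CCOC(=O)C(C(=O)OCC)c1cc(Br)cc(OC)c1OCOC | intermediate
6 | 2-[5-bromo-3-methoxy-2-(methoxymethoxy)phenyl]acetic acid | OC(=O)Cc1cc(Br)cc(OC)c1OCOC | intermediate
7 | 2-[5-bromo-3-methoxy-2-(methoxymethoxy)phenyl]acetyl fluoride | FC(=O)Cc1cc(Br)cc(OC)c1OCOC | intermediate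
8 | (S)-4-benzyl-1,3-oxazolidin-2-one | O=C1OC[C@H](Cc2ccccc2)N1 | starting material
9 | (S)-4-benzyl-3-{[5-bromo-3-methoxy-2-(methoxymethoxy)phenyl]acetyl}-1,3-oxazolidin-2-one | O=C1OC[C@H](Cc2ccccc2)N1C(=O)Cc3cc(Br)cc(OC)c3OCOC | intermediate
10 | (R)-4-benzyl-1,3-oxazolidin-2-one | O=C1OC[C@@H](Cc2ccccc2)N1 | starting material
11 | (R)-4-benzyl-3-{[5-bromo-3-methoxy-2-(methoxymethoxy)phenyl]acetyl}-1,3-oxazolidin-2-one | O=C1OC[C@@H](Cc2ccccc2)N1C(=O)Cc3cc(Br)cc(OC)c3OCOC | intermediate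
12 | vanillin (4-hydroxy-3-methoxybenzaldehyde) | COc1cc(C=O)ccc1O | starting material
13 | 3-methoxy-4-(triisopropylsilyloxy)benzaldehyde | COc1cc(C=O)ccc1O[Si](C(C)C)(C(C)C)C(C)C | intermediate
14 | (Z)-dibutylboron enolate of 9 (not isolated) | CCCCB(CCCC)O/C(=C\c1cc(Br)cc(OC)c1OCOC)N2C(=O)OC[C@@H]2Cc3ccccc3 | intermediate
15 | (4S)-4-benzyl-3-[(2S,3S)-2-[5-bromo-3-methoxy-2-(methoxymethoxy)phenyl]-3-hydroxy-3-[3-methoxy-4-(triisopropylsilyloxy)phenyl]propanoyl]-1,3-oxazolidin-2-one | O=C1OC[C@H](Cc2ccccc2)N1C(=O)[C@@H](c3cc(Br)cc(OC)c3OCOC)[C@H](O)c4ccc(O[Si](C(C)C)(C(C)C)C(C)C)c(OC)c4 | intermediate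
16 | (1S,2R)-2-[5-bromo-3-methoxy-2-(methoxymethoxy)phenyl]-1-[3-methoxy-4-(triisopropylsilyloxy)phenyl]propane-1,3-diol | OC[C@@H](c1cc(Br)cc(OC)c1OCOC)[C@H](O)c2ccc(O[Si](C(C)C)(C(C)C)C(C)C)c(OC)c2 | intermediate
17 | (1S,2R)-2-(5-bromo-2-hydroxy-3-methoxyphenyl)-1-[3-methoxy-4-(triisopropylsilyloxy)phenyl]propane-1,3-diol (not isolated) | OC[C@@H](c1cc(Br)cc(OC)c1O)[C@H](O)c2ccc(O[Si](C(C)C)(C(C)C)C(C)C)c(OC)c2 | intermediate
18 | [(2S,3R)-5-bromo-7-methoxy-2-[3-methoxy-4-(triisopropylsilyloxy)phenyl]-2,3-dihydro-1-benzofuran-3-yl]methanol (trans) | Brc1cc(OC)c2c(c1)[C@H](CO)[C@@H](c3ccc(O[Si](C(C)C)(C(C)C)C(C)C)c(OC)c3)O2 | intermediate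
19 | {[(2S,3R)-5-bromo-7-methoxy-2-[3-methoxy-4-(triisopropylsilyloxy)phenyl]-2,3-dihydro-1-benzofuran-3-yl]methoxy}(tert-butyl)dimethylsilane | Brc1cc(OC)c2c(c1)[C@H](CO[Si](C)(C)C(C)(C)C)[C@@H](c3ccc(O[Si](C(C)C)(C(C)C)C(C)C)c(OC)c3)O2 | intermediate
20 | 5-lithio derivative of 19 (not isolated) | [Li]c1cc(OC)c2c(c1)[C@H](CO[Si](C)(C)C(C)(C)C)[C@@H](c3ccc(O[Si](C(C)C)(C(C)C)C(C)C)c(OC)c3)O2 | intermediate
21 | (2S,3R)-3-[(tert-butyldimethylsilyloxy)methyl]-7-methoxy-2-[3-methoxy-4-(triisopropylsilyloxy)phenyl]-2,3-dihydro-1-benzofuran-5-carbaldehyde | O=Cc1cc(OC)c2c(c1)[C@H](CO[Si](C)(C)C(C)(C)C)[C@@H](c3ccc(O[Si](C(C)C)(C(C)C)C(C)C)c(OC)c3)O2 | intermediate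
22 | (Z)-dibutylboron enolate of 11 (not isolated) | CCCCB(CCCC)O/C(=C\c1cc(Br)cc(OC)c1OCOC)N2C(=O)OC[C@H]2Cc3ccccc3 | intermediate
23 | (4R)-4-benzyl-3-[(2R,3R)-2-[5-bromo-3-methoxy-2-(methoxymethoxy)phenyl]-3-hydroxy-3-(dihydrobenzofuran-5-yl of 21)propanoyl]-1,3-oxazolidin-2-one | O=C1OC[C@@H](Cc2ccccc2)N1C(=O)[C@H](c3cc(Br)cc(OC)c3OCOC)[C@@H](O)c4cc(OC)c5c(c4)[C@H](CO[Si](C)(C)C(C)(C)C)[C@@H](c6ccc(O[Si](C(C)C)(C(C)C)C(C)C)c(OC)c6)O5 | intermediate
24 | (1R,2S)-2-[5-bromo-3-methoxy-2-(methoxymethoxy)phenyl]-1-[(2S,3R)-3-[(tert-butyldimethylsilyloxy)methyl]-7-methoxy-2-[3-methoxy-4-(triisopropylsilyloxy)phenyl]-2,3-dihydro-1-benzofuran-5-yl]propane-1,3-diol | OC[C@H](c1cc(Br)cc(OC)c1OCOC)[C@@H](O)c2cc(OC)c3c(c2)[C@H](CO[Si](C)(C)C(C)(C)C)[C@@H](c4ccc(O[Si](C(C)C)(C(C)C)C(C)C)c(OC)c4)O3 | intermediate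
25 | (1R,2S)-2-(5-bromo-2-hydroxy-3-methoxyphenyl)-1-[(2S,3R)-3-(hydroxymethyl)-7-methoxy-2-[3-methoxy-4-(triisopropylsilyloxy)phenyl]-2,3-dihydro-1-benzofuran-5-yl]propane-1,3-diol (not isolated) | OC[C@H](c1cc(Br)cc(OC)c1O)[C@@H](O)c2cc(OC)c3c(c2)[C@H](CO)[C@@H](c4ccc(O[Si](C(C)C)(C(C)C)C(C)C)c(OC)c4)O3 | intermediate
26 | [(2R,3S)-5-bromo-2-[(2S,3R)-3-(hydroxymethyl)-7-methoxy-2-[3-methoxy-4-(triisopropylsilyloxy)phenyl]-2,3-dihydro-1-benzofuran-5-yl]-7-methoxy-2,3-dihydro-1-benzofuran-3-yl]methanol | Brc1cc(OC)c2c(c1)[C@@H](CO)[C@H](c3cc(OC)c4c(c3)[C@H](CO)[C@@H](c5ccc(O[Si](C(C)C)(C(C)C)C(C)C)c(OC)c5)O4)O2 | intermediate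
27 | bis-TBS ether of 26 | Brc1cc(OC)c2c(c1)[C@@H](CO[Si](C)(C)C(C)(C)C)[C@H](c3cc(OC)c4c(c3)[C@H](CO[Si](C)(C)C(C)(C)C)[C@@H](c5ccc(O[Si](C(C)C)(C(C)C)C(C)C)c(OC)c5)O4)O2 | intermediate
28 | 5-lithio derivative of 27 (not isolated) | [Li]c1cc(OC)c2c(c1)[C@@H](CO[Si](C)(C)C(C)(C)C)[C@H](c3cc(OC)c4c(c3)[C@H](CO[Si](C)(C)C(C)(C)C)[C@@H](c5ccc(O[Si](C(C)C)(C(C)C)C(C)C)c(OC)c5)O4)O2 | intermediate
29 | (2R,3S)-3-[(tert-butyldimethylsilyloxy)methyl]-2-[(2S,3R)-3-[(tert-butyldimethylsilyloxy)methyl]-7-methoxy-2-[3-methoxy-4-(triisopropylsilyloxy)phenyl]-2,3-dihydro-1-benzofuran-5-yl]-7-methoxy-2,3-dihydro-1-benzofuran-5-carbaldehyde | O=Cc1cc(OC)c2c(c1)[C@@H](CO[Si](C)(C)C(C)(C)C)[C@H](c3cc(OC)c4c(c3)[C@H](CO[Si](C)(C)C(C)(C)C)[C@@H](c5ccc(O[Si](C(C)C)(C(C)C)C(C)C)c(OC)c5)O4)O2 | intermediate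
30 | but-2-yne-1,4-diol | OCC#CCO | starting material
31 | 4-(triisopropylsilyloxy)but-2-yn-1-ol | OCC#CCO[Si](C(C)C)(C(C)C)C(C)C | intermediate
32 | (Z)-2-(tributylstannyl)-4-(triisopropylsilyloxy)but-2-en-1-ol | OC/C([Sn](CCCC)(CCCC)CCCC)=C/CO[Si](C(C)C)(C(C)C)C(C)C | intermediate
33 | (Z)-2-iodo-4-(triisopropylsilyloxy)but-2-en-1-ol | OC/C(I)=C/CO[Si](C(C)C)(C(C)C)C(C)C | intermediate
34 | 2-(iodomethyl)-4,4,5,5-tetramethyl-1,3,2-dioxaborolane | ICB1OC(C)(C)C(C)(C)O1 | starting material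
35 | iodo[(4,4,5,5-tetramethyl-1,3,2-dioxaborolan-2-yl)methyl]zinc (not isolated) | I[Zn]CB1OC(C)(C)C(C)(C)O1 | intermediate
36 | (E)-2-[(4,4,5,5-tetramethyl-1,3,2-dioxaborolan-2-yl)methyl]-4-(triisopropylsilyloxy)but-2-en-1-ol | OC/C(CB1OC(C)(C)C(C)(C)O1)=C/CO[Si](C(C)C)(C(C)C)C(C)C | intermediate
37 | methanesulfonate of 36 (not isolated) | CS(=O)(=O)OC/C(CB1OC(C)(C)C(C)(C)O1)=C/CO[Si](C(C)C)(C(C)C)C(C)C | intermediate
38 | 2-[(E)-2-(chloromethyl)-4-(triisopropylsilyloxy)but-2-en-1-yl]-4,4,5,5-tetramethyl-1,3,2-dioxaborolane | ClC/C(CB1OC(C)(C)C(C)(C)O1)=C/CO[Si](C(C)C)(C(C)C)C(C)C | intermediate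
39 | (4-bromo-2-methoxyphenoxy)triisopropylsilane | COc1cc(Br)ccc1O[Si](C(C)C)(C(C)C)C(C)C | intermediate
40 | pinacol borate of (1R,2R)-1-aryl-3-(chloromethyl)-2-[(triisopropylsilyloxy)methyl]but-3-en-1-ol, aryl as in 29, syn (not isolated) | ClCC(=C)[C@H](CO[Si](C(C)C)(C(C)C)C(C)C)[C@@H](OB1OC(C)(C)C(C)(C)O1)c2cc(OC)c3c(c2)[C@@H](CO[Si](C)(C)C(C)(C)C)[C@H](c4cc(OC)c5c(c4)[C@H](CO[Si](C)(C)C(C)(C)C)[C@@H](c6ccc(O[Si](C(C)C)(C(C)C)C(C)C)c(OC)c6)O5)O3 | intermediate
41 | (2R,3R)-2-aryl-4-methylidene-3-[(triisopropylsilyloxy)methyl]oxolane, aryl as in 29, 2,3-cis | C=C1CO[C@@H](c2cc(OC)c3c(c2)[C@@H](CO[Si](C)(C)C(C)(C)C)[C@H](c4cc(OC)c5c(c4)[C@H](CO[Si](C)(C)C(C)(C)C)[C@@H](c6ccc(O[Si](C(C)C)(C(C)C)C(C)C)c(OC)c6)O5)O3)[C@H]1CO[Si](C(C)C)(C(C)C)C(C)C | intermediate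
42 | B-{[all-cis-5-aryl-4-[(triisopropylsilyloxy)methyl]oxolan-3-yl]methyl}-9-borabicyclo[3.3.1]nonane (not isolated) | B1(C2CCCC1CCC2)C[C@H]3CO[C@@H](c4cc(OC)c5c(c4)[C@@H](CO[Si](C)(C)C(C)(C)C)[C@H](c6cc(OC)c7c(c6)[C@H](CO[Si](C)(C)C(C)(C)C)[C@@H](c8ccc(O[Si](C(C)C)(C(C)C)C(C)C)c(OC)c8)O7)O5)[C@H]3CO[Si](C(C)C)(C(C)C)C(C)C | intermediate
43 | penta-silyl ether of the target: (2R,3R,4R)-2-aryl-4-[3-methoxy-4-(triisopropylsilyloxy)benzyl]-3-[(triisopropylsilyloxy)methyl]oxolane, aryl as in 29 | COc1cc(C[C@H]2CO[C@@H](c3cc(OC)c4c(c3)[C@@H](CO[Si](C)(C)C(C)(C)C)[C@H](c5cc(OC)c6c(c5)[C@H](CO[Si](C)(C)C(C)(C)C)[C@@H](c7ccc(O[Si](C(C)C)(C(C)C)C(C)C)c(OC)c7)O6)O4)[C@H]2CO[Si](C(C)C)(C(C)C)C(C)C)ccc1O[Si](C(C)C)(C(C)C)C(C)C | intermediate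
44 | target CNP0395728.1 | COc1cc(C[C@H]2CO[C@@H](c3cc(OC)c4c(c3)[C@@H](CO)[C@H](c3cc(OC)c5c(c3)[C@H](CO)[C@@H](c3ccc(O)c(OC)c3)O5)O4)[C@H]2CO)ccc1O | target

**Step count and risks**

Total step count: 27. Longest linear sequence: 19 steps (steps 1–6, 9–18, 25–27).

Steps most likely to fail:

Step 25. The hindered β,γ-disubstituted boronate may add slowly to the electron-rich aldehyde, catalyst control of the aldehyde face may be incomplete (leakage to the (2S,3S)-oxolane), or silyl migration may precede ring closure. The fallback replaces catalyst control by auxiliary control and sets out from 29 and 10. Methyl 3-hydroxypropanoate is silylated (TIPSCl, imidazole) to methyl 3-(triisopropylsilyloxy)propanoate F1, saponified (LiOH) to 3-(triisopropylsilyloxy)propanoic acid F2 and attached to 10 (PivCl, Et3N, LiCl) to give (R)-4-benzyl-3-[3-(triisopropylsilyloxy)propanoyl]-1,3-oxazolidin-2-one F3. An Evans syn-aldol reaction of F3 (Bu2BOTf, iPr2NEt, −78 °C) with 29 should give the syn adduct F4 with C7 and C8 fixed by the auxiliary. Transamidation (MeNHOMe·HCl, AlMe3) gives the Weinreb amide F5, and chloromethyllithium (ICH2Cl, MeLi·LiBr, −78 °C) gives the α-chloroketone F6, whose C7 alkoxide closes the ring on warming (5-exo-tet) to the 2,3-cis oxolan-3-one F7. Petasis methylenation (Cp2TiMe2, toluene, 65 °C, non-basic so the centre next to the ketone is not epimerised) then returns to the route at 41.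

Step 26. The borane may attack the wrong face (C4 epimer), or transmetalation of the β-branched alkylborane may be slow and lose out to protodeboronation. The fallback forms the C(sp3)–C(sp2) bond by cross-electrophile coupling and sets out from 42. Oxidation (NaBO3·4H2O, THF/H2O) gives the primary alcohol F8, at which stage C4 epimers should be separable by chromatography. Appel iodination (I2, PPh3, imidazole) gives the iodide F9, and nickel-catalysed reductive coupling with 39 (NiCl2(dme), 4,4'-di-tert-butyl-2,2'-bipyridine, Zn, DMA) returns to the route at 43.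

Step 22. The borylmethylzinc reagent may be protonated by the free hydroxyl or couple sluggishly with the trisubstituted alkenyl iodide. The fallback builds the allylboronate by one-carbon homologation and sets out from 33. Silylation (TESCl, imidazole) gives the triethylsilyl ether F10; Miyaura borylation (B2pin2, PdCl2(PPh3)2, KOPh, toluene, 50 °C) with retention of geometry gives the alkenylboronate F11; Matteson homologation (BrCH2Cl, n-BuLi, THF, −78 °C to rt) inserts CH2 into the C–B bond and gives the allylboronate F12; selective removal of the triethylsilyl group (PPTS, MeOH, 0 °C) returns to the route at 36.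

Further compounds
F1 | step 25 | methyl 3-(triisopropylsilyloxy)propanoate | COC(=O)CCO[Si](C(C)C)(C(C)C)C(C)C
F2 | step 25 | 3-(triisopropylsilyloxy)propanoic acid | OC(=O)CCO[Si](C(C)C)(C(C)C)C(C)C
F3 | step 25 | (R)-4-benzyl-3-[3-(triisopropylsilyloxy)propanoyl]-1,3-oxazolidin-2-one | O=C1OC[C@@H](Cc2ccccc2)N1C(=O)CCO[Si](C(C)C)(C(C)C)C(C)C
F4 | step 25 | (4R)-4-benzyl-3-[(2R,3R)-3-aryl-3-hydroxy-2-[(triisopropylsilyloxy)methyl]propanoyl]-1,3-oxazolidin-2-one, aryl as in 29, syn | O=C1OC[C@@H](Cc2ccccc2)N1C(=O)[C@H](CO[Si](C(C)C)(C(C)C)C(C)C)[C@@H](O)c3cc(OC)c4c(c3)[C@@H](CO[Si](C)(C)C(C)(C)C)[C@H](c5cc(OC)c6c(c5)[C@H](CO[Si](C)(C)C(C)(C)C)[C@@H](c7ccc(O[Si](C(C)C)(C(C)C)C(C)C)c(OC)c7)O6)O4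
F5 | step 25 | (2R,3R)-3-aryl-3-hydroxy-N-methoxy-N-methyl-2-[(triisopropylsilyloxy)methyl]propanamide, aryl as in 29 | CON(C)C(=O)[C@H](CO[Si](C(C)C)(C(C)C)C(C)C)[C@@H](O)c1cc(OC)c2c(c1)[C@@H](CO[Si](C)(C)C(C)(C)C)[C@H](c3cc(OC)c4c(c3)[C@H](CO[Si](C)(C)C(C)(C)C)[C@@H](c5ccc(O[Si](C(C)C)(C(C)C)C(C)C)c(OC)c5)O4)O2
F6 | step 25 | 4-aryl-1-chloro-4-hydroxy-3-[(triisopropylsilyloxy)methyl]butan-2-one, aryl as in 29, configuration as in F5 | ClCC(=O)[C@H](CO[Si](C(C)C)(C(C)C)C(C)C)[C@@H](O)c1cc(OC)c2c(c1)[C@@H](CO[Si](C)(C)C(C)(C)C)[C@H](c3cc(OC)c4c(c3)[C@H](CO[Si](C)(C)C(C)(C)C)[C@@H](c5ccc(O[Si](C(C)C)(C(C)C)C(C)C)c(OC)c5)O4)O2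
F7 | step 25 | cis-5-aryl-4-[(triisopropylsilyloxy)methyl]oxolan-3-one, aryl as in 29, configuration as in 41 | O=C1CO[C@@H](c2cc(OC)c3c(c2)[C@@H](CO[Si](C)(C)C(C)(C)C)[C@H](c4cc(OC)c5c(c4)[C@H](CO[Si](C)(C)C(C)(C)C)[C@@H](c6ccc(O[Si](C(C)C)(C(C)C)C(C)C)c(OC)c6)O5)O3)[C@H]1CO[Si](C(C)C)(C(C)C)C(C)C
F8 | step 26 | [all-cis-5-aryl-4-[(triisopropylsilyloxy)methyl]oxolan-3-yl]methanol, aryl as in 29 | OC[C@H]1CO[C@@H](c2cc(OC)c3c(c2)[C@@H](CO[Si](C)(C)C(C)(C)C)[C@H](c4cc(OC)c5c(c4)[C@H](CO[Si](C)(C)C(C)(C)C)[C@@H](c6ccc(O[Si](C(C)C)(C(C)C)C(C)C)c(OC)c6)O5)O3)[C@H]1CO[Si](C(C)C)(C(C)C)C(C)C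
F9 | step 26 | all-cis-2-aryl-4-(iodomethyl)-3-[(triisopropylsilyloxy)methyl]oxolane, aryl as in 29 | IC[C@H]1CO[C@@H](c2cc(OC)c3c(c2)[C@@H](CO[Si](C)(C)C(C)(C)C)[C@H](c4cc(OC)c5c(c4)[C@H](CO[Si](C)(C)C(C)(C)C)[C@@H](c6ccc(O[Si](C(C)C)(C(C)C)C(C)C)c(OC)c6)O5)O3)[C@H]1CO[Si](C(C)C)(C(C)C)C(C)C
F10 | step 22 | (Z)-triethyl{[2-iodo-4-(triisopropylsilyloxy)but-2-en-1-yl]oxy}silane | CC[Si](CC)(CC)OC/C(I)=C/CO[Si](C(C)C)(C(C)C)C(C)C
F11 | step 22 | (E)-triethyl{[2-(4,4,5,5-tetramethyl-1,3,2-dioxaborolan-2-yl)-4-(triisopropylsilyloxy)but-2-en-1-yl]oxy}silane | CC[Si](CC)(CC)OC/C(B1OC(C)(C)C(C)(C)O1)=C/CO[Si](C(C)C)(C(C)C)C(C)C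
F12 | step 22 | (E)-triethyl{[2-[(4,4,5,5-tetramethyl-1,3,2-dioxaborolan-2-yl)methyl]-4-(triisopropylsilyloxy)but-2-en-1-yl]oxy}silane | CC[Si](CC)(CC)OC/C(CB1OC(C)(C)C(C)(C)O1)=C/CO[Si](C(C)C)(C(C)C)C(C)C
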